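**Two partners.** In a one-step world reagent would have one partner and no share to ask about. Here it has two: catalyst intermediate B, which leads it on to target, and the target itself, which it turns into over-reaction product.

| flask | starting material | reagent | precatalyst | temperature | time | remark |
|---|---|---|---|---|---|---|
| Wednesday's | 0.30 M | 0.285 M | 15 mM | 25 °C | 6.0 h |  |
| Sunday's | 0.30 M | 0.285 M | 15 mM | −5 °C | 6.0 h |  |
| Friday's | 0.30 M | 0.285 M | 15 mM | 55 °C | 6.0 h |  |
| Thursday's | 0.30 M | 0.285 M | 15 mM |  | 6.0 h | at −5 °C until 3.0 h, from then on at 55 °C |

1. which flask leads in share of target in all that became target or over-reaction product ("all alike" within 1.5 percentage points) (Wednesday's / Sunday's / Friday's / Thursday's / all alike)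
2. share of target in all that became target or over-reaction product, Wednesday's
3. share of target in all that became target or over-reaction product, Sunday's
4. share of target in all that became target or over-reaction product, Friday's
5. share of target in all that became target or over-reaction product, Thursday's

- the list of constants is for 25 °C, to be carried to other temperatures by the activation energies and enthalpies

    starting material + free catalyst ⇌ catalyst intermediate A (K1 = 5.0 M⁻¹, k1 = 7.07 M⁻¹ min⁻¹, Ea1 = 63.0 kJ mol⁻¹, ΔH1 = −14.0 kJ mol⁻¹)
    catalyst intermediate A → catalyst intermediate B (k2 = 0.493 min⁻¹, Ea2 = 76.0 kJ mol⁻¹)
    reagent + catalyst intermediate B → catalyst intermediate C (k3 = 2.33 M⁻¹ min⁻¹, Ea3 = 40.0 kJ mol⁻¹)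
    catalyst intermediate C → by-product + catalyst intermediate D (k4 = 0.537 min⁻¹, Ea4 = 92.0 kJ mol⁻¹)
    catalyst intermediate D ⇌ free catalyst + target (K5 = 3.33 M, k5 = 0.557 min⁻¹, Ea5 = 82.0 kJ mol⁻¹, ΔH5 = −26.0 kJ mol⁻¹)
    precatalyst → free catalyst (k6 = 0.00371 min⁻¹, Ea6 = 101 kJ mol⁻¹)
    reagent + target → over-reaction product (k7 = 0.0123 M⁻¹ min⁻¹, Ea7 = 67.0 kJ mol⁻¹)
    (constants at 25 °C)

**Crossing level.** I defined P× as the target concentration at which target takes reagent as fast as B does, with the whole catalyst charge sitting as B. At 55 °C it came to 1.05 M, and this crossing level is the quantity I carried. Target climbs from nothing, so over-reaction product over target comes to about reagent spent divided by 2P×. The share is then the reciprocal of one plus that ratio.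

**Upper bound.** Reagent was the smaller charge, the limiting reagent, so I took its whole charge as spent. With the catalyst wholly as B, I put Friday's share below 88.0%.

**Lower bound.** At the start of Friday's flask, the catalyst waited 0.344 min as B and 0.456 min in the rest of the round. That put 43.0% of it in B, and scaling P× by this portion gave 76.0%. The precatalyst's half-life there, 4.51 min, was shorter than the reagent's time of 15.2 min, so I let it pass.

**Tightening.** With reagent at half its charge, B's portion rose to 52.5%. I committed to 79.5% for Friday's flask. Thursday's cold half opened hardly any precatalyst, and its hot half outlasted the reagent's time, so I gave Thursday's 79.5%.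

**The clock.** In Sunday's flask the precatalyst's half-life, 297 h, exceeded the run, so control passed from reagent to time. Catalyst appeared evenly and target grew at least as the square of time, which put Sunday's share above 98.0%. Wednesday's flask lay between the two regimes, from 61.3% by the clock to 95.2% by the crossing level. So the leader was Sunday's.

**The forecast.** The forecast named Sunday's, with 80%, 98.8%, 82% and 82% in the order Wednesday's, Sunday's, Friday's, Thursday's; its ground for the leader was that at the coldest temperature “the precatalyst barely activates, so only a trace of target forms and almost none of it goes on to over-reaction”.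

**The result.** The simulation gave Sunday's as leader, with 80.6%, 98.4%, 81.4% and 81.4% in the same order, and Friday's share stood inside my bracket.

**At the turn.** In Thursday's flask at 3.23 h, reagent reacted with B 4.6 times as fast as with target, and target was made 4.69 times as fast as it was used up, each step taken net. That flask ended with reagent at 0% of its charge, target at 65.2% and over-reaction product at 14.9%.

**Less reagent.** For a neighbour of Thursday's flask charged with 0.071 M of reagent, the crossing level gave a ceiling of 96.7%. The neighbour's computed share was 95.8%.

(The numbers come from no measurement.)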